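## The problem

1. The target is an eremophilane (numbering: ring A = C1–C5 and C10, ring B = C5–C10, C14 on C5, C15 on C4, C11–C13 on C7): a cis-4,5-dimethyl octalin whose ring B is a cross-conjugated 9-hydroxy-7(11),9-dien-8-one, and whose ring A carries an equatorial ester at C3.
2. The three stereocentres are contiguous in ring A: the quaternary C5, C4 with its methyl cis to the C5 methyl, and C3 with its oxygen trans to both methyls (3R,4R,5R).
3. C4 and C5 have to be set together and absolutely; once they are in place, the axial C5 methyl and the equatorial C4 methyl shield one face of ring A and can steer events at C3.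
4. C3 itself has no functional neighbour: it lies three bonds from C10 and cannot be reached by enolate or allyl chemistry from ring B.
5. The acyl group is a (2Z)-4-acyloxy-3-methylbut-2-enoate carrying an angelate; both Z double bonds isomerise on activation, with nucleophilic catalysts or with base, and the 4-hydroxy acid closes to a five-membered lactone as soon as its oxygen is free.
6. The diosphenol is acidic, acylates as easily as the C3 alcohol and is sensitive to oxidants, and three ester links forbid hydroxide or hydride late in the route.
7. The enabling feature is that all fifteen skeletal carbons, the cis methyls at C4 and C5, the C9=C10 double bond and the three-carbon branch at C7 are those of (+)-aristolochene (4) in the same absolute configuration. The oxygens at C8 and C9 sit on or next to the alkene the cyclase leaves, and C7 ends up sp2.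

## Retrosynthesis

**20 ⇒ 19.** No skeletal bond is cut: the C9 enol of 20 is traced back to the 9,10-epoxy-8-ketone 19, whose C10–O bond is the one broken in the forward sense. The neighbouring choice, acylating a 3,9-diol, would put the side-chain acid on the enol oxygen as well and would need a protecting group. The oxirane is needed anyway to bring oxygen to C9, so it masks the diosphenol at no cost. 19 is an isomer of 20. The forward step needs an acid that opens the oxirane at the tertiary C10 and removes H9 but leaves the angelate and the Z-enoate alone.

**19 ⇒ 8 + 17.** The C3 O–acyl bond is cut. This makes the route convergent and keeps organocopper chemistry and the acid-labile tert-butyl ester away from the terpenoid. Building the chain stepwise on 8 would expose the epoxy enone to those reagents. 8 has only one hydroxyl group. The forward acyl transfer must keep the 2Z geometry of 17 and go with retention at C3.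

**17 ⇒ 16 ⇒ 13 + 14.** The carboxyl group is unmasked from a tert-butyl ester, and the angelate ester bond is cut to the Z-hydroxy ester 13 and angelic acid 14. A tert-butyl ester is chosen over methyl or allyl because it is slow to lactonise onto the cis hydroxyl and is removed by acid without touching an allylic ester. The forward acylation must not convert the angelate into the tiglate.

**13 ⇒ 12 ⇒ 11 ⇒ 9.** The C3–CH3 bond of the butenoate is cut: syn addition of a methyl–copper reagent to the ynoate 11 fixes the 2Z geometry, which carbonyl olefination of an acyloxy ketone would deliver only as a mixture. 11 comes from the silyl-protected propargyl alcohol 9 by C-acylation of its acetylide 10. The oxygen is carried as a silyl ether because an acyloxy group at that position would be a leaving group towards the cuprate.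

**8 ⇒ 7.** The oxirane is removed to give the enone of isopetasol 7. Nucleophilic epoxidation is preferred to peracid, which would attack the electron-richer isopropylidene. The forward step must choose the C9=C10 enone over the tetrasubstituted C7=C11 enone.

**7 ⇒ 6.** The C3–O bond is cut to a C–H bond of dehydrofukinone 6. This is the one disconnection without a functional handle, and it is where the plan needs reinforcing.
- A chemical relay from the C8 carbonyl through C10, C1 and C2 costs at least three steps of uncertain selectivity, so a haem monooxygenase is used instead.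
- The hydroxylation is placed at the dienone stage. The hydrocarbon 4 offers two electron-rich alkenes and a reactive allylic C1. In 6 the allylic positions are deactivated by the carbonyl, and the carbonyl gives the enzyme a polar anchor at the end of the molecule remote from C3.
- The product 7 is a known natural product, which makes the assignment of site and configuration unambiguous.
- The forward step asks for C3 selectivity and for removal of the equatorial hydrogen.

**6 ⇒ 5 ⇒ 4.** The C8 carbonyl is removed and the C7=C11 alkene is returned to the isopropenyl position. C8 is the allylic methylene on the CH end of the only ring alkene of 4, the position radical allylic oxidation prefers, and the resulting β,γ-unsaturated ketone 5 moves into conjugation with base, which erases C7.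

**4 ⇒ 3.** The key disconnection cuts C6–C7 and C5–C10 and reverses the hydride and methyl shifts, unfolding both rings and all three stereocentres of 4 into the acyclic diphosphate 3. No chemical cation–olefin cyclisation delivers this rearranged skeleton in one enantiomer; the cyclase does so from its native substrate. The precursor is achiral and acyclic.

**3 ⇒ 2 ⇒ 1.** The diphosphate is cut at C–O to the allylic chloride 2 and this to farnesol 1. Both steps must keep the 2E geometry, because the cyclase accepts only the 2E,6E isomer.

## Roads not taken

**Alternative 1:** The cut is C3–C4 and C5–C10, with ring A read as a 7-oxanorbornene. The furyl enone A1 (a 2-furyl group joined through C9–C8–C7–C6 to an (E)-tigloyl ketone, silyl ether at C8) would undergo a MeAlCl2-promoted intramolecular Diels–Alder reaction to the oxa-bridged octalinone A2.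
- Merits: both rings close at once, the cis methyls at C4 and C5 follow from the alkene geometry, and the bridging oxygen already sits on C3. In that respect it is better than the chosen plan, which must find the C3 oxygen by C–H oxidation. It also needs no enzyme.
- Weak points: furan cycloadditions are reversible, and this one has to form a quaternary carbon from a trisubstituted dienophile, with facial control resting on a remote silyl ether. A2 carries a ketone at C6 that the target lacks and has no isopropylidene, no C9 oxygen and a C1=C2 alkene; removing the C6 carbonyl next to the quaternary centre is an awkward end-game.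
- Comparison: the chosen plan delivers all fifteen carbons in the right place in one step and needs no deoxygenation, at the price of one enzymatic hydroxylation of uncertain selectivity.

**Alternative 2:** The cut is C4–C5. The (S)-Hajos–Parrish ketone A3 would be converted into a 1,1-dibromoethyl carbinol at its saturated ketone; bromine–lithium exchange and migration of the quaternary carbon to the carbenoid would expand the five-membered ring to the dione A4.
- Merits: C5 comes from a cheap enantiopure building block, the C3 oxygen is present from the start as a ketone, the C8 enone is in place, and the C4 methyl can equilibrate to the equatorial, correct epimer. On the C3 oxygen and on scalability this route is stronger than the chosen one.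
- Weak points: the migration must select the quaternary carbon over the methylene, and the enone must be masked during the carbenoid chemistry. Hydride reduction of the C3 ketone is hindered on the axial trajectory by the syn-axial C5 methyl and should favour the wrong, axial alcohol. The isopropylidene and the C9 oxygen still have to be added.
- Comparison: the chosen plan carries the three-carbon branch from the start and sets C3 in the hydroxylation itself, which targets the equatorial C–H bond, but it depends on finding a suitable enzyme variant.

**Alternative 3:** The cut is C4–C5. The epoxy phenol A5 would, under a mild Lewis acid, attack the distal epoxide carbon through its para carbon in a 6-endo mode to give the methoxy dienone A6.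
- Merits: one step sets C3, C4 and the quaternary C5 from an epoxide made by asymmetric catalysis, and ring B emerges at the diosphenol oxidation level as its methyl ether. No other route matches the target's oxygen pattern so directly, and here it is clearly better than the chosen plan.
- Weak points: 6-endo opening at a secondary epoxide carbon competes with 5-exo opening, O-alkylation and ortho attack, and the dienone can rearrange under the Lewis acid. The isopropylidene must be added across the C6=C7 enone, and the methyl enol ether must be cleaved in the presence of three esters.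
- Comparison: the chosen plan sets against this a key step that is the native reaction of its catalyst, with no regiochemical choice left open.

Key step: step 3

Assumption: 8 (and hence 19) is drawn as the 9,10-epoxide on the face of the C5 methyl group, the epimer expected from alkaline epoxidation of angularly methylated octalones; the other epimer would serve equally, since C9 and C10 lose their configuration in step 13.

Assumption: 9 and 14 are bought; the cyclase, the P450 variants and glucose dehydrogenase are obtained by routine expression and are used as catalysts.

## Route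

Step 1
Reactants: 1 (2E,6E)-farnesol
Product: 2 (2E,6E)-farnesyl chloride
Conditions: NCS, Me2S, CH2Cl2, −40 to 0 °C
Reagents that add atoms: N-chlorosuccinimide, ClN1C(=O)CCC1=O
Why: Corey–Kim chlorination; chloride displaces the alkoxysulfonium group at the primary allylic carbon by SN2, so neither allylic transposition nor loss of the 2E geometry is expected.

Step 2
Reactants: 2 (2E,6E)-farnesyl chloride
Product: 3 (2E,6E)-farnesyl diphosphate trisammonium salt
Conditions: (Bu4N)3HP2O7, MeCN, rt; then cation-exchange resin (NH4+ form), aq NH4HCO3/i-PrOH; cellulose chromatography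
Reagents that add atoms: tris(tetrabutylammonium) hydrogen diphosphate, CCCC[N+](CCCC)(CCCC)CCCC.CCCC[N+](CCCC)(CCCC)CCCC.CCCC[N+](CCCC)(CCCC)CCCC.OP(=O)([O-])OP(=O)([O-])[O-]; ammonium hydrogencarbonate, [NH4+].OC([O-])=O
Why: SN2 displacement of the allylic chloride by the diphosphate trianion in a dipolar aprotic solvent, the standard diphosphorylation of allylic halides; ion exchange gives the water-soluble ammonium salt that the cyclase accepts.

Step 3
Reactants: 3 (2E,6E)-farnesyl diphosphate trisammonium salt
Product: 4 (+)-aristolochene [(4S,5R,7S)-eremophila-9,11-diene]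
Conditions: recombinant aristolochene synthase (Penicillium roqueforti enzyme expressed in E. coli), MgCl2 (5 mM), Tris buffer pH 7.5, 2-mercaptoethanol, pentane overlay, 25 °C
Reagents that add atoms: none
Why: This is the native reaction of a class one terpene cyclase: Mg2+-assisted ionisation of the allylic diphosphate gives the farnesyl cation, whose C6 terminus is attacked by the distal C7=C11 alkene (eremophilane numbering) to close the ten-membered ring, exo with respect to that alkene, and loss of a C12 proton gives enzyme-bound germacrene A. Reprotonation at C1 triggers transannular attack of the C4=C5 alkene on C10, which forms C5–C10 and both six-membered rings at once (6-endo for ring A, 6-exo for ring B with respect to C4=C5) and leaves the eudesmane cation at C4. A 1,2-hydride shift from C5 to C4 and a 1,2-methyl shift from C10 to C5 then take place on opposite faces, and loss of H9 ends the cascade at the C9=C10 alkene. The closest known reaction type is the enzymatic cation–olefin cyclisation of farnesyl diphosphate to germacrane, eudesmane and eremophilane hydrocarbons, of which this is the documented case. C7 is set by the face of the C7=C11 alkene that the folded chain presents to C6. C5 and C4 are set by the conformation in which germacrene A is held for the transannular closure, together with the suprafacial course of the two shifts, so that the C4 and C5 methyls end cis. The step needs completion past germacrene A and loss of H9 and not H1; both are secured by the active-site template and its base, and the 2E,6E purity of 3 from steps 1 and 2 secures correct folding.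

Step 4
Reactants: 4 (+)-aristolochene
Product: 6 dehydrofukinone [(4S,5R)-eremophila-7(11),9-dien-8-one], via (4S,5R,7S)-eremophila-9,11-dien-8-one 5 (not isolated)
Conditions: t-BuOOH, Rh2(cap)4 (dirhodium tetrakis(caprolactamate), 1 mol%), K2CO3, CH2Cl2, rt; then DBU, rt
Reagents that add atoms: tert-butyl hydroperoxide, CC(C)(C)OO
Why: Radical allylic C–H oxidation: hydrogen abstraction at C8 gives the allyl radical with a tertiary C10 terminus, which is trapped at the secondary end and oxidised to the ketone, the regiochemistry of the valencene-to-nootkatone oxidation. DBU then moves the β,γ-isopropenyl alkene into conjugation (the petasin-to-isopetasin type of isomerisation), which removes the C7 stereocentre.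

Step 5
Reactants: 6 dehydrofukinone
Product: 7 isopetasol [(3R,4R,5R)-3-hydroxyeremophila-7(11),9-dien-8-one]
Conditions: P450 BM3 (CYP102A1) variant chosen from a terpenoid-hydroxylating panel, NADP+ (cat.), D-glucose, glucose dehydrogenase, air, KPi buffer pH 8.0, 2% EtOH, 25 °C
Reagents that add atoms: dioxygen, O=O
Why: P450 hydroxylation of an unactivated ring methylene by hydrogen abstraction and oxygen rebound with retention, the reaction type by which such enzymes oxidise ring A of decalin sesquiterpenoids. A variant is sought that binds the C8 carbonyl near the channel entrance and presents the distal C3 methylene to the haem; its equatorial hydrogen, on the face away from both methyls, is the exposed one and should give the 3R alcohol. The product can be checked against natural isopetasol.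

Step 6
Reactants: 7 isopetasol
Product: 8 (3R,4R,5R,9R,10R)-9,10-epoxy-3-hydroxyeremophil-7(11)-en-8-one
Conditions: 30% H2O2, NaOH (aq), MeOH, 0 °C
Reagents that add atoms: hydrogen peroxide, OO
Why: Weitz–Scheffer epoxidation; hydroperoxide should add to C10 of the trisubstituted ring enone and not to the tetrasubstituted isopropylidene enone, as piperitenone gives its ring epoxide. The oxirane is expected mainly on the face of the angular methyl, as with 4-en-3-one steroids, and its configuration is of no consequence.

Step 7
Reactants: 9 tert-butyldimethyl(prop-2-yn-1-yloxy)silane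
Product: 11 tert-butyl 4-[(tert-butyldimethylsilyl)oxy]but-2-ynoate, via lithium acetylide 10 (not isolated)
Conditions: n-BuLi, THF, −78 °C; then Boc2O, −78 to 0 °C
Reagents that add atoms: di-tert-butyl dicarbonate, CC(C)(C)OC(=O)OC(=O)OC(C)(C)C
Why: Deprotonation of the terminal alkyne and C-acylation of the lithium acetylide with the dicarbonate, a standard preparation of tert-butyl ynoates.

Step 8
Reactants: 11 tert-butyl 4-[(tert-butyldimethylsilyl)oxy]but-2-ynoate
Product: 12 tert-butyl (2Z)-4-[(tert-butyldimethylsilyl)oxy]-3-methylbut-2-enoate
Conditions: Me2CuLi (from MeLi and CuI), THF, −78 °C; then MeOH, aq NH4Cl, −78 °C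
Reagents that add atoms: lithium dimethylcuprate, [Li+].C[Cu-]C
Why: Syn carbocupration of a 2-ynoate by a Gilman cuprate; protonation at −78 °C, before the alkenylcopper can equilibrate, puts the new methyl and the hydrogen cis and hence the silyloxymethyl group and the ester cis (2Z).

Step 9
Reactants: 12 tert-butyl (2Z)-4-[(tert-butyldimethylsilyl)oxy]-3-methylbut-2-enoate
Product: 13 tert-butyl (2Z)-4-hydroxy-3-methylbut-2-enoate
Conditions: HF·pyridine, THF, 0 °C
Reagents that add atoms: none
Why: Fluoride cleavage of the silyl ether under buffered conditions; the bulky tert-butyl ester should slow lactonisation onto the cis hydroxyl, and 13 is used at once.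

Step 10
Reactants: 13 tert-butyl (2Z)-4-hydroxy-3-methylbut-2-enoate; 14 angelic acid [(2Z)-2-methylbut-2-enoic acid]
Product: 16 tert-butyl (2Z)-3-methyl-4-{[(2Z)-2-methylbut-2-enoyl]oxy}but-2-enoate, via angelic 2,4,6-trichlorobenzoic anhydride 15 (not isolated)
Conditions: 14, 2,4,6-Cl3C6H2COCl, Et3N, toluene, rt; then 13, rt to 60 °C
Reagents that add atoms: none
Why: Yamaguchi-type mixed-anhydride esterification run without DMAP, the variant known to transfer the angeloyl group without isomerisation to the tiglate; the primary alcohol attacks the less hindered angeloyl carbonyl.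

Step 11
Reactants: 16 tert-butyl (2Z)-3-methyl-4-{[(2Z)-2-methylbut-2-enoyl]oxy}but-2-enoate
Product: 17 (2Z)-3-methyl-4-{[(2Z)-2-methylbut-2-enoyl]oxy}but-2-enoic acid
Conditions: TFA, CH2Cl2, 0 °C to rt
Reagents that add atoms: none
Why: Acidolysis of the tert-butyl ester with loss of 2-methylpropene; the allylic angelate and both alkenes should be inert, and the carboxyl stays protonated, so it cannot displace the angelate.

Step 12
Reactants: 8 (3R,4R,5R,9R,10R)-9,10-epoxy-3-hydroxyeremophil-7(11)-en-8-one; 17 (2Z)-3-methyl-4-{[(2Z)-2-methylbut-2-enoyl]oxy}but-2-enoic acid
Product: 19 (3R,4R,5R,9R,10R)-9,10-epoxy-8-oxoeremophil-7(11)-en-3-yl (2Z)-3-methyl-4-{[(2Z)-2-methylbut-2-enoyl]oxy}but-2-enoate, via 2,4,6-trichlorobenzoic mixed anhydride 18 (not isolated)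
Conditions: 17, 2,4,6-Cl3C6H2COCl, Et3N, toluene, 0 °C; then 8, DMAP, 0 °C to rt
Reagents that add atoms: none
Why: Yamaguchi esterification; DMAP attacks the less hindered enoyl carbonyl of the mixed anhydride and the equatorial C3 alcohol is acylated with retention. Low temperature and a short reaction time are chosen to keep the 2Z geometry, and the epoxy ketone is inert to amine bases.

Step 13
Reactants: 19 (3R,4R,5R,9R,10R)-9,10-epoxy-8-oxoeremophil-7(11)-en-3-yl (2Z)-3-methyl-4-{[(2Z)-2-methylbut-2-enoyl]oxy}but-2-enoate
Product: 20 (3R,4R,5R)-9-hydroxy-8-oxoeremophila-7(11),9-dien-3-yl (2Z)-3-methyl-4-{[(2Z)-2-methylbut-2-enoyl]oxy}but-2-enoate (CNP0228871.1)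
Conditions: H2SO4 (cat.), AcOH, 15–20 °C
Reagents that add atoms: none
Why: Acid-catalysed isomerisation of an α,β-epoxy ketone to a diosphenol, as 4,5-epoxy-3-keto steroids give 4-hydroxy-4-en-3-ones: the protonated oxirane opens at the tertiary C10 and loss of the acidic H9 gives the C9 enol conjugated with C8=O. Both oxirane epimers converge, and C3, C4 and C5 are not involved.

## Compound list

1 | (2E,6E)-farnesol | CC(C)=CCC/C(C)=C/CC/C(C)=C/CO | starting material
2 | (2E,6E)-farnesyl chloride | CC(C)=CCC/C(C)=C/CC/C(C)=C/CCl | intermediate
3 | (2E,6E)-farnesyl diphosphate trisammonium salt | CC(C)=CCC/C(C)=C/CC/C(C)=C/COP(=O)([O-])OP(=O)([O-])[O-].[NH4+].[NH4+].[NH4+] | intermediate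
4 | (+)-aristolochene [(4S,5R,7S)-eremophila-9,11-diene] | C[C@H]1CCCC2=CC[C@H](C(C)=C)C[C@]12C | intermediate
5 | (4S,5R,7S)-eremophila-9,11-dien-8-one | C[C@H]1CCCC2=CC(=O)[C@H](C(C)=C)C[C@]12C | intermediate (not isolated)
6 | dehydrofukinone [(4S,5R)-eremophila-7(11),9-dien-8-one] | C[C@H]1CCCC2=CC(=O)C(=C(C)C)C[C@]12C | intermediate
7 | isopetasol [(3R,4R,5R)-3-hydroxyeremophila-7(11),9-dien-8-one] | O[C@@H]1CCC2=CC(=O)C(=C(C)C)C[C@]2(C)[C@H]1C | intermediate
8 | (3R,4R,5R,9R,10R)-9,10-epoxy-3-hydroxyeremophil-7(11)-en-8-one | O[C@@H]1CC[C@@]23O[C@H]3C(=O)C(=C(C)C)C[C@]2(C)[C@H]1C | intermediate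
9 | tert-butyldimethyl(prop-2-yn-1-yloxy)silane | C#CCO[Si](C)(C)C(C)(C)C | starting material
10 | lithium acetylide of 9 [lithium 3-(tert-butyldimethylsilyloxy)prop-1-yn-1-ide] | [Li]C#CCO[Si](C)(C)C(C)(C)C | intermediate (not isolated)
11 | tert-butyl 4-[(tert-butyldimethylsilyl)oxy]but-2-ynoate | CC(C)(C)OC(=O)C#CCO[Si](C)(C)C(C)(C)C | intermediate
12 | tert-butyl (2Z)-4-[(tert-butyldimethylsilyl)oxy]-3-methylbut-2-enoate | CC(C)(C)[Si](C)(C)OC/C(C)=C\C(=O)OC(C)(C)C | intermediate
13 | tert-butyl (2Z)-4-hydroxy-3-methylbut-2-enoate | OC/C(C)=C\C(=O)OC(C)(C)C | intermediate
14 | angelic acid [(2Z)-2-methylbut-2-enoic acid] | C/C=C(/C)C(=O)O | starting material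
15 | angelic 2,4,6-trichlorobenzoic anhydride | C/C=C(/C)C(=O)OC(=O)c1c(Cl)cc(Cl)cc1Cl | intermediate (not isolated)
16 | tert-butyl (2Z)-3-methyl-4-{[(2Z)-2-methylbut-2-enoyl]oxy}but-2-enoate | C/C=C(/C)C(=O)OC/C(C)=C\C(=O)OC(C)(C)C | intermediate
17 | (2Z)-3-methyl-4-{[(2Z)-2-methylbut-2-enoyl]oxy}but-2-enoic acid | C/C=C(/C)C(=O)OC/C(C)=C\C(=O)O | intermediate
18 | mixed anhydride of 17 and 2,4,6-trichlorobenzoic acid | C/C=C(/C)C(=O)OC/C(C)=C\C(=O)OC(=O)c1c(Cl)cc(Cl)cc1Cl | intermediate (not isolated)
19 | (3R,4R,5R,9R,10R)-9,10-epoxy-8-oxoeremophil-7(11)-en-3-yl (2Z)-3-methyl-4-{[(2Z)-2-methylbut-2-enoyl]oxy}but-2-enoate | C/C=C(/C)C(=O)OC/C(C)=C\C(=O)O[C@@H]1CC[C@@]23O[C@H]3C(=O)C(=C(C)C)C[C@]2(C)[C@H]1C | intermediate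
20 | (3R,4R,5R)-9-hydroxy-8-oxoeremophila-7(11),9-dien-3-yl (2Z)-3-methyl-4-{[(2Z)-2-methylbut-2-enoyl]oxy}but-2-enoate (CNP0228871.1) | C/C=C(/C)C(=O)OC/C(C)=C\C(=O)O[C@@H]1CCC2=C(O)C(=O)C(=C(C)C)C[C@]2(C)[C@H]1C | target

## Step count and risks

Total step count: 13 (steps 1–6 and 12–13 on the terpenoid line, steps 7–11 for the side-chain acid).
Longest linear sequence: 8 steps (1, 2, 3, 4, 5, 6, 12, 13).

**Step 5 (C3 hydroxylation), the least certain step.** The enzyme may oxidise other sites (the allylic C1, C2, the C12 and C13 methyls), may epoxidise C7=C11, or may remove the axial C3 hydrogen and give the C3 epimer; no variant is yet known for this substrate. The fallback is a chemical relay that sets out from 6 and returns at 7.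
- Dehydrogenation with DDQ through the ring dienol should give (4S,5R)-eremophila-1,7(11),9-trien-8-one F5.
- Riley oxidation with SeO2 at C3, the only allylic methylene of the new C1=C2 alkene, with the reagent approaching anti to the angular methyl, should give (3R,4R,5R)-3-hydroxyeremophila-1,7(11),9-trien-8-one F6.
- Hydrogenation of the disubstituted C1=C2 alkene over RhCl(PPh3)3 should then give 7.

**Step 3 (key step).** Turnover may stall at preparative concentration through precipitation of magnesium diphosphate complexes, product inhibition or slow catalysis. The cascade may also stop at germacrene A or end by loss of H1, and 3 may hydrolyse to the alcohol. The fallback sets out from farnesol 1 and returns at 4: a one-pot cascade in which an ATP-dependent alcohol kinase and an isoprenyl phosphate kinase (ATP recycled from acetyl phosphate by acetate kinase) form (2E,6E)-farnesyl phosphate F1 and then 3 at low steady-state concentration. The cyclase and an organic overlay are present throughout, so that 3 is consumed as it forms.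

**Step 4 (allylic oxidation).** Hydrogen abstraction may be poorly site-selective (C1, or the allylic C–H bonds of the isopropenyl group), and the enone may be over-oxidised to the enedione. The fallback sets out from 4 and returns at 5, which DBU converts into 6 as in step 4.
- mCPBA epoxidises the trisubstituted alkene anti to the C5 methyl to give 9,10-epoxyeremophil-11-ene F2.
- PhSeNa opens it at C9 to the trans hydroxy selenide 9-(phenylselanyl)eremophil-11-en-10-ol F3.
- H2O2 oxidation and selenoxide elimination give the tertiary allylic alcohol eremophila-8,11-dien-10-ol F4.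
- Pyridinium chlorochromate (PCC) then effects the Babler–Dauben oxidative transposition to 5.

**Step 13 (epoxide to diosphenol).** The strong acid may isomerise the angelate to the tiglate or cause acyl exchange, and the C10 cation may be diverted into acyl or methyl migration. The fallback sets out from 8 and returns at 20, with the rearrangement done before the acid-sensitive chain is present.
- 8 with H2SO4 in AcOH should give (3R,4R,5R)-3,9-dihydroxyeremophila-7(11),9-dien-8-one F9.
- The acidic enol is silylated selectively (TESCl, Et3N, −78 °C) to (3R,4R,5R)-3-hydroxy-9-(triethylsilyloxy)eremophila-7(11),9-dien-8-one F10.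
- Yamaguchi esterification with 17 gives the 9-O-triethylsilyl ether of the target F11, and HF·pyridine releases 20.

**Step 12 (esterification).** Activation of the Z acid may erode the 2Z geometry through a vinylketene or reversible DMAP addition, and slow acylation of the hindered alcohol may divert 18 to the trichlorobenzoate. The fallback sets out from 8 and returns at 19; it activates the alcohol instead of the acid.
- Dess–Martin oxidation gives (4R,5R,9R,10R)-9,10-epoxyeremophil-7(11)-ene-3,8-dione F7.
- LiBH(s-Bu)3 at −78 °C, attacking from the equatorial direction, gives the axial alcohol (3S,4R,5R,9R,10R)-9,10-epoxy-3-hydroxyeremophil-7(11)-en-8-one F8.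
- Mitsunobu esterification of F8 with 17 (PPh3, DIAD) gives 19 with inversion at C3.

## Further compounds

F1 | step 3 | (2E,6E)-farnesyl phosphate | CC(C)=CCC/C(C)=C/CC/C(C)=C/COP(=O)(O)O
F2 | step 4 | 9,10-epoxyeremophil-11-ene (oxirane anti to the C5 methyl) | C1CC[C@]23O[C@@H]3C[C@H](C(C)=C)C[C@]2(C)[C@H]1C
F3 | step 4 | 9-(phenylselanyl)eremophil-11-en-10-ol (selenium syn, hydroxyl anti to the C5 methyl) | C1CC[C@@]2(O)[C@@H]([Se]c3ccccc3)C[C@H](C(C)=C)C[C@]2(C)[C@H]1C
F4 | step 4 | eremophila-8,11-dien-10-ol (hydroxyl anti to the C5 methyl) | C1CC[C@@]2(O)C=C[C@H](C(C)=C)C[C@]2(C)[C@H]1C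
F5 | step 5 | (4S,5R)-eremophila-1,7(11),9-trien-8-one | C1C=CC2=CC(=O)C(=C(C)C)C[C@]2(C)[C@H]1C
F6 | step 5 | (3R,4R,5R)-3-hydroxyeremophila-1,7(11),9-trien-8-one | O[C@@H]1C=CC2=CC(=O)C(=C(C)C)C[C@]2(C)[C@H]1C
F7 | step 12 | (4R,5R,9R,10R)-9,10-epoxyeremophil-7(11)-ene-3,8-dione | O=C1CC[C@@]23O[C@H]3C(=O)C(=C(C)C)C[C@]2(C)[C@H]1C
F8 | step 12 | (3S,4R,5R,9R,10R)-9,10-epoxy-3-hydroxyeremophil-7(11)-en-8-one | O[C@H]1CC[C@@]23O[C@H]3C(=O)C(=C(C)C)C[C@]2(C)[C@H]1C
F9 | step 13 | (3R,4R,5R)-3,9-dihydroxyeremophila-7(11),9-dien-8-one | O[C@@H]1CCC2=C(O)C(=O)C(=C(C)C)C[C@]2(C)[C@H]1C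
F10 | step 13 | (3R,4R,5R)-3-hydroxy-9-(triethylsilyloxy)eremophila-7(11),9-dien-8-one | O[C@@H]1CCC2=C(O[Si](CC)(CC)CC)C(=O)C(=C(C)C)C[C@]2(C)[C@H]1C
F11 | step 13 | (3R,4R,5R)-8-oxo-9-(triethylsilyloxy)eremophila-7(11),9-dien-3-yl (2Z)-3-methyl-4-{[(2Z)-2-methylbut-2-enoyl]oxy}but-2-enoate | C/C=C(/C)C(=O)OC/C(C)=C\C(=O)O[C@@H]1CCC2=C(O[Si](CC)(CC)CC)C(=O)C(=C(C)C)C[C@]2(C)[C@H]1C
A1 | alternative 1 | (2R,5E)-2-(tert-butyldimethylsilyloxy)-1-(furan-2-yl)-5-methylhept-5-en-4-one | C/C=C(\C)C(=O)C[C@H](O[Si](C)(C)C(C)(C)C)Cc1ccco1
A2 | alternative 1 | 3,10-epoxy-8-(tert-butyldimethylsilyloxy)-4,5-dimethyloctalin-6-one with C1=C2 (eremophilane numbering) | C[C@H]1[C@H]2C=C[C@@]3(O2)C[C@@H](O[Si](C)(C)C(C)(C)C)CC(=O)[C@]13C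
A3 | alternative 2 | (S)-Hajos–Parrish ketone [(7aS)-7a-methyl-2,3,7,7a-tetrahydro-1H-indene-1,5(6H)-dione] | O=C1CCC2=CC(=O)CC[C@]12C
A4 | alternative 2 | (1R,8aR)-1,8a-dimethyl-3,4,8,8a-tetrahydronaphthalene-2,6(1H,7H)-dione | O=C1CCC2=CC(=O)CC[C@]2(C)[C@H]1C
A5 | alternative 3 | 2-methoxy-4-methyl-3-{2-[(2R,3R)-3-methyloxiran-2-yl]ethyl}phenol | COc1c(O)ccc(C)c1CC[C@H]1O[C@@H]1C
A6 | alternative 3 | (3R,4R,5R)-3-hydroxy-9-methoxy-4,5-dimethyloctalin-6,9-dien-8-one (eremophilane numbering) | O[C@@H]1CCC2=C(OC)C(=O)C=C[C@]2(C)[C@H]1C
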